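The numbers in the tables were computed on assumed constants, noise included.

Early in the beta run, which is the asked flask followed so far, 66.7% of the substrate has gone in by 0.333 min, and substrate already reads 0% while target and open intermediate together read 64.0%. So I take the opening of substrate as a fast step and reckon with what it leaves: open intermediate waiting for partner.

| flask | substrate | partner | remark | time |
|---|---|---|---|---|
| beta | 2 mM (in portions, 3) | 2 mM | the very flask that is asked about, followed so far; portions every 12 s |  |
| delta | 2 mM (in portions, 3) | 1.3 mM | run made earlier; portions every 12 s |  |
| flask | 2.0 mM (in portions, 3) | 2.00 mM | the portions of substrate follow each other after 12 s, the first at the start | 20 min |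

| run | time / min | substrate / % | target / % | open intermediate / % |
|---|---|---|---|---|
| beta | 0.333 | 0 | 42 | 22 |
| beta | 0.667 | 0 | 69 | 33 |
| beta | 1.50 | 2 | 84 | 15 |
| beta | 4.00 | 2 | 88 | 10 |
| delta | 1.00 | 0 | 54 | 43 |
| delta | 3.00 | 0 | 60 | 36 |
| delta | 5.00 | 1 | 62 | 34 |
| delta | 8.00 | 0 | 61 | 36 |

(each reading ± 1.5 percentage points)

1. at 20 min, what has stopped the reaction, if anything has (forward and back rates have come level / all of the substrate has reacted / it is still moving)
2. part of the substrate gone at 20 min
3. the target standing at 20 min, as a percentage of the substrate charged
4. the open intermediate standing at 20 min, as a percentage of the substrate charged

- the reaction counts as stopped when no species that holds the substrate changes by six tenths of a point or more over the second half of the time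

With the main step by itself, each partner turns one open intermediate into target, so

target share = w · c(partner) / c(substrate), with w = 1.

That gives 65.0% in the delta run, where partner is the limiting reagent, and 100% in the flask.

The next process is a loss of partner, since delta's target lies flat at 61.0% and beta reads 88% at 4.00 min. I call w the partner yield, the target made per partner charged, and read it from beta:

w = 88% · 2 mM / 2 mM = 0.880

Delta reads 0.938, so the yield falls as the charge rises, and both readings carry the scatter. The flask has beta's charges, so w takes its target from 100% to 88.0% and leaves 12.0% as open intermediate.

The rest is a small gap in delta's balance, 3.33%, which brings the flask's open intermediate down to 8.67%. I commit to a stop with the substrate reacted away, as the last substrate readings are 0% in delta and 2% in beta against a scatter of 1.5 percentage points, but this is a judgement, for these runs fit forward and back rates come level as well.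

The forecast gives 88% target, 11% open intermediate and 99% of the substrate gone, close to my numbers, but its stop differs from mine: forward and back rates have come level, “so it looks like equilibrium”.

The flask at 20 min stands at 87.1% target and 10.1% open intermediate, with 100% of the substrate gone: all of the substrate has reacted.

    substrate → open intermediate (k = 1.17 /s)
    partner → second intermediate (k = 0.0383 /s)
    open intermediate + second intermediate → target (k = 2080 /M/s)
    2 second intermediate → homo product (k = 1890 /M/s)
    substrate + open intermediate → side product (k = 35.2 /M/s)

Partner in the flask stands at 0% of its charge, and the homo product, at 0.129 mM, holds 0.258 mM of partner, which is the charge less the target made, a partner yield of 0.871 against 0.880. Taken to the neighbour flask with 1.2 mM of partner, delta's 0.938 gives a target of 56.3%, and that flask stands at 56.7%.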